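**Retrosynthetic overview** (target numbered as a chromane: O1, C2 … C8a)
- Pyran ring C is made last from δ-lactone 18: vinyl adds to the lactone carbonyl (C2), then AlMe3 methylates the C2 oxocarbenium ion anti to the axial 8a-CH3. The lactone comes from acid-mediated capture of the C8a cation by the C4a side-chain acid.
- Cyclohexane ring B is closed in one [3+3] Mukaiyama aldol/Mukaiyama–Michael cascade that forms C8–C8a and C5–C6 from two acyclic fragments (ketone-derived enol silane 6 and keto-enoate 8).
- Enabling feature: in ring B, C8a (tertiary ether carbon) and C5 (quaternary, β to the carbonyl of its CH2CO2H arm) are 1,3-related across C4a, and both are electrophile-derived. C6–C7–C8 is the α–C(=O)–α′ unit of a methyl ketone once C7 carries a temporary carbonyl.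
- Order of rings: ring B (step 5), lactone ring (step 9), converted into pyran ring C (steps 11–12). The C7 ketone is removed in steps 6–7.
- The route is racemic up to lactone acid 16; absolute configuration is fixed by classical resolution (step 10).

Key step: step 5

Remark: keto-enoate 8 epimerises at its CH through the dienol, so 9–16 are racemates (SMILES show the enantiomer carried on; 9–15 are C8a-epimer mixtures), and step 10 is written for the amine enantiomer that gives the less soluble salt of the required acid.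

**Step 1**
Reactants: 1 methyl 2-methylpropanoate; 2 3-chloro-2-methylprop-1-ene
Product: 3 methyl 2,2,4-trimethylpent-4-enoate
Conditions: LiN(i-Pr)2, THF, −78 °C; then 2, DMPU, −78 → 23 °C
Reagents that add atoms: none
Why: Ester enolate alkylation (SN2 on an allylic chloride) should install the gem-dimethyl quaternary carbon; no stereocentre is formed.

**Step 2**
Reactants: 3 methyl 2,2,4-trimethylpent-4-enoate
Product: 5 methyl 2,2-dimethyl-4-oxopentanoate, via ozonide 4 (not isolated)
Conditions: O3, CH2Cl2, −78 °C; then Me2S, −78 → 23 °C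
Reagents that add atoms: ozone, [O-][O+]=O
Why: Ozonolysis with reductive work-up should cleave the 1,1-disubstituted alkene to the methyl ketone without touching the ester.

**Step 3**
Reactants: 5 methyl 2,2-dimethyl-4-oxopentanoate
Product: 6 methyl 2,2-dimethyl-4-[(trimethylsilyl)oxy]pent-4-enoate
Conditions: LiN(i-Pr)2, THF, −78 °C; Me3SiCl, −78 → 0 °C
Reagents that add atoms: chlorotrimethylsilane, C[Si](C)(C)Cl
Why: Kinetic silyl enol ether formation should occur at the methyl group, because the CH2 is neopentyl and the ester has no α-hydrogen.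

**Step 4**
Reactants: 7 methyl 4-acetyl-5-oxohexanoate
Product: 8 dimethyl (2E)-4-acetyl-3-methylhept-2-enedioate
Conditions: Ph3P=CHCO2Me (1.2 equiv), PhCO2H (0.1 equiv), toluene, 110 °C
Reagents that add atoms: methyl (triphenylphosphoranylidene)acetate, COC(=O)C=P(c1ccccc1)(c1ccccc1)c1ccccc1
Why: Wittig olefination with a stabilised ylide at one of the two equivalent acetyl groups should give the (E)-enoate (ester trans to the branched carbon), the minor (Z)-isomer being lost as its 2-pyranone.

**Step 5**
Reactants: 6 methyl 2,2-dimethyl-4-[(trimethylsilyl)oxy]pent-4-enoate; 8 dimethyl (2E)-4-acetyl-3-methylhept-2-enedioate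
Product: 12 methyl 3-[6-hydroxy-3-(1-methoxy-2-methyl-1-oxopropan-2-yl)-2-(2-methoxy-2-oxoethyl)-2,6-dimethyl-4-oxocyclohexyl]propanoate, via aldol silyl ether 9 (not isolated), via enol silane 10 (not isolated), via cyclised silyl ketene acetal 11 (not isolated)
Conditions: Me3SiOTf (0.2 equiv), CH2Cl2, −78 °C; then Me3SiOTf (2.5 equiv), Et3N (3 equiv), −78 → 0 °C; 1 M HCl, THF, 0 °C
Reagents that add atoms: none
Why: Catalytic Me3SiOTf activates the acetyl carbonyl of 8 for Mukaiyama aldol addition of the terminal carbon of 6 (bond C8–C8a, giving 9); Me3SiOTf/Et3N then converts the ketone of 9 into enol silane 10, whose C6 carbon adds to the silyl-activated (E)-enoate in an intramolecular Mukaiyama–Michael reaction (bond C5–C6, quaternary C5) to give 11, which acidic work-up hydrolyses to 12. The closest known reactions are the isophorone-type ketone/enone [3+3] condensation and one-pot enol silane formation/Mukaiyama–Michael additions under Me3SiOTf/amine. Ring B closes in a 6-(enolendo)-exo-trig mode through a chair-like transition state. C4a is fixed by the aldol event and should then control C5: its side chain sits equatorial and H-4a eclipses the enoate C=C (allylic 1,3-strain), so the CH–CO2Me arm becomes equatorial and 5-CH3 axial, anti to H-4a. C6 carries its ester-bearing group equatorial and can equilibrate α to the ketone; C8a forms as an epimer mixture that is corrected in step 9. The step needs enolisation toward C6 rather than C8 (the unproductive enol silane should revert) and no β-elimination of the silyl ether, which the low temperature and non-basic medium should secure.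

**Step 6**
Reactants: 12 hydroxy ketone triester
Product: 13 tosylhydrazone of 12
Conditions: TsNHNH2 (1.5 equiv), MeOH, 50 °C
Reagents that add atoms: 4-methylbenzenesulfonohydrazide, Cc1ccc(cc1)S(=O)(=O)NN
Why: Hydrazone condensation under neutral conditions should engage only the ketone and avoid retro-aldol cleavage or dehydration of the tertiary β-hydroxy group.

**Step 7**
Reactants: 13 tosylhydrazone
Product: 14 methyl 3-[2-hydroxy-5-(1-methoxy-2-methyl-1-oxopropan-2-yl)-6-(2-methoxy-2-oxoethyl)-2,6-dimethylcyclohexyl]propanoate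
Conditions: catecholborane (3 equiv), CHCl3, 0 °C; then NaOAc·3H2O, 60 °C
Reagents that add atoms: none
Why: Tosylhydrazone reduction (hydride addition, then loss of sulfinate and N2 from the diazene) should turn the temporary C7 carbonyl into CH2 under near-neutral conditions that spare the esters and the tertiary alcohol.

**Step 8**
Reactants: 14 hydroxy triester
Product: 15 3-[6-(carboxymethyl)-2-hydroxy-5-(1-methoxy-2-methyl-1-oxopropan-2-yl)-2,6-dimethylcyclohexyl]propanoic acid
Conditions: LiOH (6 equiv), THF/MeOH/H2O, 45 °C; then 1 M HCl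
Reagents that add atoms: lithium hydroxide, [Li+].[OH-]
Why: Saponification should cleave the two unhindered methyl esters, while the α,α-dimethyl ester on C6 is too hindered to react.

**Step 9**
Reactants: 15 hydroxy diacid
Product: 16 2-[6-(1-methoxy-2-methyl-1-oxopropan-2-yl)-5,8a-dimethyl-2-oxo-octahydro-2H-chromen-5-yl]acetic acid (racemate, relative configuration 4aS,5R,6S,8aS)
Conditions: CF3CO2H, CH2Cl2, 0 → 23 °C
Reagents that add atoms: none
Why: Acid-mediated lactonisation through the tertiary C8a cation (as in the cyclisation of labdane-type hydroxy or unsaturated acids to trans-fused lactones) should let the C4a side-chain carboxyl attack anti to the axial 5-CH3, giving equatorial C–O, axial 8a-CH3 and a trans ring fusion from both C8a epimers; the bridged lactone from the C5 arm would need a diaxial chair and is disfavoured.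

**Step 10**
Reactants: 16 racemic lactone acid
Product: 17 1-phenylethylammonium 2-[(4aS,5R,6S,8aS)-6-(1-methoxy-2-methyl-1-oxopropan-2-yl)-5,8a-dimethyl-2-oxo-octahydro-2H-chromen-5-yl]acetate
Conditions: 1-phenylethylamine (0.55 equiv) as the single enantiomer that crystallises with the required acid, EtOAc/i-PrOH, 60 → 4 °C, two recrystallisations
Reagents that add atoms: 1-phenylethylamine, CC(N)c1ccccc1
Why: Classical resolution by diastereomeric salt crystallisation should deliver the (4aS,5R,6S,8aS) acid as its less soluble salt and so fix the absolute configuration of all ring stereocentres.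

**Step 11**
Reactants: 17 resolved ammonium salt
Product: 19 2-[(4aS,5R,6S,8aS)-2-ethenyl-2-hydroxy-6-(1-methoxy-2-methyl-1-oxopropan-2-yl)-5,8a-dimethyl-octahydro-2H-chromen-5-yl]acetic acid (C2 anomers), via free lactone acid 18 (not isolated)
Conditions: 1 M HCl/EtOAc (extractive release of 18); then vinylmagnesium bromide (3.2 equiv), THF, −78 °C; aq NH4Cl
Reagents that add atoms: vinylmagnesium bromide, C=C[Mg]Br
Why: Grignard mono-addition to a δ-lactone should stop at the tetrahedral alkoxide at −78 °C; the first equivalent turns the acid into an inert carboxylate and the hindered ester is not attacked.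

**Step 12**
Reactants: 19 vinyl lactol
Product: 20 2-[(2R,4aS,5R,6S,8aS)-2-ethenyl-6-(1-methoxy-2-methyl-1-oxopropan-2-yl)-2,5,8a-trimethyl-octahydro-2H-chromen-5-yl]acetic acid (target)
Conditions: AlMe3 (6 equiv), CH2Cl2, −78 → 0 °C; aq potassium sodium tartrate
Reagents that add atoms: trimethylaluminium, C[Al](C)C
Why: Lewis-acid ionisation of the hemiketal to the cyclic oxocarbenium ion and methyl transfer from aluminium (C-glycosylation-type substitution) should place the methyl on the face opposite the axial 8a-CH3, so 2-CH3 ends equatorial and the vinyl group axial, cis to 8a-CH3 (2R).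

**Compound list**
1 | methyl 2-methylpropanoate | COC(=O)C(C)C | starting material
2 | 3-chloro-2-methylprop-1-ene | C=C(C)CCl | starting material
3 | methyl 2,2,4-trimethylpent-4-enoate | COC(=O)C(C)(C)CC(C)=C | intermediate
4 | methyl 2,2-dimethyl-3-(3-methyl-1,2,4-trioxolan-3-yl)propanoate (ozonide) | COC(=O)C(C)(C)CC1(C)OCOO1 | intermediate (not isolated)
5 | methyl 2,2-dimethyl-4-oxopentanoate | COC(=O)C(C)(C)CC(C)=O | intermediate
6 | methyl 2,2-dimethyl-4-[(trimethylsilyl)oxy]pent-4-enoate | COC(=O)C(C)(C)CC(=C)O[Si](C)(C)C | intermediate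
7 | methyl 4-acetyl-5-oxohexanoate | COC(=O)CCC(C(C)=O)C(C)=O | starting material
8 | dimethyl (2E)-4-acetyl-3-methylhept-2-enedioate (racemic, C4 labile) | COC(=O)/C=C(\C)C(C(C)=O)CCC(=O)OC | intermediate
9 | dimethyl (2E)-4-{7-methoxy-6,6-dimethyl-4,7-dioxo-2-[(trimethylsilyl)oxy]heptan-2-yl}-3-methylhept-2-enedioate (diastereomer mixture) | COC(=O)C(C)(C)CC(=O)CC(C)(O[Si](C)(C)C)C(CCC(=O)OC)/C(C)=C/C(=O)OC | intermediate (not isolated)
10 | dimethyl (2E)-4-{7-methoxy-6,6-dimethyl-7-oxo-2,4-bis[(trimethylsilyl)oxy]hept-4-en-2-yl}-3-methylhept-2-enedioate | COC(=O)C(C)(C)C=C(O[Si](C)(C)C)CC(C)(O[Si](C)(C)C)C(CCC(=O)OC)/C(C)=C/C(=O)OC | intermediate (not isolated)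
11 | cyclised silyl ketene acetal, 8a-O-silyl ether (ring configuration as in 12) | CC1(O[Si](C)(C)C)CC(=O)[C@H](C(C)(C)C(=O)OC)[C@@](C)(C=C(OC)O[Si](C)(C)C)[C@@H]1CCC(=O)OC | intermediate (not isolated)
12 | methyl 3-[6-hydroxy-3-(1-methoxy-2-methyl-1-oxopropan-2-yl)-2-(2-methoxy-2-oxoethyl)-2,6-dimethyl-4-oxocyclohexyl]propanoate (racemate; H-1 anti to 2-CH3, 3-substituent cis to 2-CH3; both C6 carbinol epimers) | CC1(O)CC(=O)[C@H](C(C)(C)C(=O)OC)[C@@](C)(CC(=O)OC)[C@@H]1CCC(=O)OC | intermediate
13 | 4-methylbenzenesulfonylhydrazone of 12 (same configuration) | CC1(O)CC(=NNS(=O)(=O)c2ccc(C)cc2)[C@H](C(C)(C)C(=O)OC)[C@@](C)(CC(=O)OC)[C@@H]1CCC(=O)OC | intermediate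
14 | methyl 3-[2-hydroxy-5-(1-methoxy-2-methyl-1-oxopropan-2-yl)-6-(2-methoxy-2-oxoethyl)-2,6-dimethylcyclohexyl]propanoate (racemate, carbinol epimers) | CC1(O)CC[C@H](C(C)(C)C(=O)OC)[C@@](C)(CC(=O)OC)[C@@H]1CCC(=O)OC | intermediate
15 | 3-[6-(carboxymethyl)-2-hydroxy-5-(1-methoxy-2-methyl-1-oxopropan-2-yl)-2,6-dimethylcyclohexyl]propanoic acid (racemate, carbinol epimers) | CC1(O)CC[C@H](C(C)(C)C(=O)OC)[C@@](C)(CC(=O)O)[C@@H]1CCC(=O)O | intermediate
16 | rac-2-[(4aS,5R,6S,8aS)-6-(1-methoxy-2-methyl-1-oxopropan-2-yl)-5,8a-dimethyl-2-oxo-octahydro-2H-chromen-5-yl]acetic acid | O=C1CC[C@H]2[C@](C)(CC(=O)O)[C@@H](C(C)(C)C(=O)OC)CC[C@]2(C)O1 | intermediate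
17 | 1-phenylethylammonium salt of the (4aS,5R,6S,8aS) lactone acid (the amine, one enantiomer, is drawn without its configuration throughout) | O=C1CC[C@H]2[C@](C)(CC(=O)[O-])[C@@H](C(C)(C)C(=O)OC)CC[C@]2(C)O1.CC([NH3+])c1ccccc1 | intermediate
18 | 2-[(4aS,5R,6S,8aS)-6-(1-methoxy-2-methyl-1-oxopropan-2-yl)-5,8a-dimethyl-2-oxo-octahydro-2H-chromen-5-yl]acetic acid (single enantiomer) | O=C1CC[C@H]2[C@](C)(CC(=O)O)[C@@H](C(C)(C)C(=O)OC)CC[C@]2(C)O1 | intermediate (not isolated)
19 | 2-[(4aS,5R,6S,8aS)-2-ethenyl-2-hydroxy-6-(1-methoxy-2-methyl-1-oxopropan-2-yl)-5,8a-dimethyl-octahydro-2H-chromen-5-yl]acetic acid (C2 anomers) | OC1(C=C)CC[C@H]2[C@](C)(CC(=O)O)[C@@H](C(C)(C)C(=O)OC)CC[C@]2(C)O1 | intermediate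
20 | 2-[(2R,4aS,5R,6S,8aS)-2-ethenyl-6-(1-methoxy-2-methyl-1-oxopropan-2-yl)-2,5,8a-trimethyl-octahydro-2H-chromen-5-yl]acetic acid | C=C[C@@]1(C)CC[C@H]2[C@](C)(CC(=O)O)[C@@H](C(C)(C)C(=O)OC)CC[C@]2(C)O1 | target

**Step count and risks**
Total steps: 12. Longest linear sequence: 11 (steps 1–3 and 5–12).

Steps most likely to fail:

1. Step 5. The cascade may stall after the aldol addition, lose the β-silyloxy group by elimination, or close ring B with poor facial selectivity at C5 (the side chain instead of H-4a eclipsing the enoate).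

2. Step 12. Methyl may add in a conjugate sense to the vinyl-substituted oxocarbenium ion or to the open hydroxy-enone tautomer, and facial control may erode. Fallback, setting out from 18: LiC≡CSiMe3 (3 equiv, THF, −78 °C) should give the alkynyl lactol 2-[(4aS,5R,6S,8aS)-2-hydroxy-6-(1-methoxy-2-methyl-1-oxopropan-2-yl)-5,8a-dimethyl-2-[(trimethylsilyl)ethynyl]-octahydro-2H-chromen-5-yl]acetic acid F1. AlMe3 should methylate its propargylic oxocarbenium ion at C2 only, giving the (2R)-2-methyl-2-[(trimethylsilyl)ethynyl] ether F2. K2CO3 in MeOH should remove silicon to give the (2R)-2-ethynyl ether F3, and H2 over Pd/CaCO3 poisoned with Pb(OAc)2 and quinoline should give the vinyl group, returning at 20.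

3. Step 7. Hydrazone formation may stall at the hindered ketone, or the β-hydroxy tosylhydrazone may dehydrate or fragment during reduction. Fallback, setting out from 12: NaBH4 in MeOH should give the diol methyl 3-[4,6-dihydroxy-3-(1-methoxy-2-methyl-1-oxopropan-2-yl)-2-(2-methoxy-2-oxoethyl)-2,6-dimethylcyclohexyl]propanoate F4. 1,1′-Thiocarbonyldiimidazole should acylate only the secondary alcohol to give the imidazole-1-carbothioate F5, and Barton–McCombie deoxygenation (Bu3SnH, AIBN, toluene, 110 °C) should return to the route at 14.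

**Further compounds**
F1 | step 12 | 2-[(4aS,5R,6S,8aS)-2-hydroxy-6-(1-methoxy-2-methyl-1-oxopropan-2-yl)-5,8a-dimethyl-2-[(trimethylsilyl)ethynyl]-octahydro-2H-chromen-5-yl]acetic acid | C[Si](C)(C)C#CC1(O)CC[C@H]2[C@](C)(CC(=O)O)[C@@H](C(C)(C)C(=O)OC)CC[C@]2(C)O1
F2 | step 12 | 2-[(2R,4aS,5R,6S,8aS)-6-(1-methoxy-2-methyl-1-oxopropan-2-yl)-2,5,8a-trimethyl-2-[(trimethylsilyl)ethynyl]-octahydro-2H-chromen-5-yl]acetic acid | C[Si](C)(C)C#C[C@@]1(C)CC[C@H]2[C@](C)(CC(=O)O)[C@@H](C(C)(C)C(=O)OC)CC[C@]2(C)O1
F3 | step 12 | 2-[(2R,4aS,5R,6S,8aS)-2-ethynyl-6-(1-methoxy-2-methyl-1-oxopropan-2-yl)-2,5,8a-trimethyl-octahydro-2H-chromen-5-yl]acetic acid | C#C[C@@]1(C)CC[C@H]2[C@](C)(CC(=O)O)[C@@H](C(C)(C)C(=O)OC)CC[C@]2(C)O1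
F4 | step 7 | methyl 3-[4,6-dihydroxy-3-(1-methoxy-2-methyl-1-oxopropan-2-yl)-2-(2-methoxy-2-oxoethyl)-2,6-dimethylcyclohexyl]propanoate | CC1(O)CC(O)[C@H](C(C)(C)C(=O)OC)[C@@](C)(CC(=O)OC)[C@@H]1CCC(=O)OC
F5 | step 7 | O-secondary 1H-imidazole-1-carbothioate of F4 | CC1(O)CC(OC(=S)n2ccnc2)[C@H](C(C)(C)C(=O)OC)[C@@](C)(CC(=O)OC)[C@@H]1CCC(=O)OC
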